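A small charge of pre-initiator, 2.3 mol% on the free monomer, stood in a flask of 0.063 M that I had followed for 6.00 h as the south run. I wanted its average chain length at 50 h, and my evidence was that short run and a longer south-west run at 0.032 M with the same loading.

| setting | south | south-west | flask |
|---|---|---|---|
| free monomer | 0.063 M | 0.032 M | 0.063 M |
| pre-initiator | 2.3 mol% | 2.3 mol% | 2.3 mol% |
| remark | the very flask that is asked about, followed so far | run made earlier |  |
| time |  |  | 50 h |

| run | time / h | monomer in chains / % | free monomer / % |
|---|---|---|---|
| south | 1.50 | 0 | 100.3 |
| south | 3.00 | 0.5 | 100.5 |
| south | 5.00 | 0 | 99.8 |
| south | 6.00 | 0.2 | 99.6 |
| south-west | 4.00 | 0.2 | 100.4 |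
| south-west | 12.0 | 0.8 | 98.9 |
| south-west | 25.0 | 5.1 | 95.1 |
| south-west | 40.0 | 13.1 | 87.0 |

(standard deviation of a reading: 0.5 percentage points)

- whether the average number of monomer units in a chain (chains begun, living or dead) reaches 40 by 50 h (no / yes)
- average number of monomer units in a chain (chains begun, living or dead) at 50 h

- the average divides the monomer in chains by the number of chains begun, living and dead together
- candidate steps: free monomer + initiator -> living end + monomer in chains; free monomer + living end -> monomer in chains + living end; pre-initiator <-> initiator
- the earlier runs do not show the number of chains; that part of a forecast is a guess

I built the flask up one step at a time. With growth on a fixed number of living ends, free monomer would fall pseudo-first-order, its logarithm growing as time; but between 25.0 h and 40.0 h of the south-west run that logarithm grew 2.77 times as read, against 1.60 for time and 2.56 for its square. Adding chain starts, with ends building up steadily, gives the square, so I reckoned from that last scattered reading: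

ramp time, south-west = 40.0 h ÷ √(−ln 87.0%) = 107 h

This ramp time, the time by which the logarithm of the fraction of free monomer left has fallen by one under a steady build-up of ends, goes as the inverse of the charge at fixed loading, since a chain start takes free monomer and initiator, and both scale with the charge:

ramp time, flask = 107 h × 0.032 M ÷ 0.063 M = 54.4 h

free monomer left in the flask at 50 h = 43.0%

The remaining step is the release of initiator from pre-initiator, and with the whole loading begun as chains my reckoned conversion gives:

average with the whole loading begun = reacted fraction ÷ loading = 24.8

On that reckoning the average stood above 40 if under 61.9% of the pre-initiator had begun chains by 50 h. I read the square law up to 40.0 h of the south-west run as ends still building, took the share begun in the flask to be below that, and answered yes; the earlier runs do not show the number of chains, so I gave no average of my own.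

The forecast, which is not my reckoning, answered yes with 50, saying of its chain count: “This part is a guess”. The flask gives yes with 144, and free monomer 46.1% against my 43.0%.

    free monomer + initiator → living end + monomer in chains (k = 9.20 × 10⁻⁵ /M/s)
    free monomer + living end → monomer in chains + living end, rate k2*[living end]*[free monomer] (k = 0.0350 /M/s)
    pre-initiator ⇌ initiator (K = 0.370, k = 1.20 × 10⁻⁵ /s)

In the flask at 32.2 h, free monomer was used on living ends 200 times as fast as in chain starts. At 50.0 h the living ends stood at 0.375% of the free monomer charged, which is 16.3% of the loading. The flask's free monomer at that time gives a ramp time of 56.8 h; scaled by the charges to the south-west run, that is 112 h, which puts free monomer at 95.1% at 25.0 h, where the reading was 95.1%.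

The numbers in the tables are simulated on assumed constants; the scatter is artificial.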